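**Retrosynthetic overview**
1. 8 ⇒ 7: exchange of two Bu4N+ for two H+. The sulfates travel as lipophilic salts and the free acid is released last.
2. 7 ⇒ 4: the key disconnection is the 3'-O–CH3 carbon–oxygen bond. It is made late, on the already sulfated flavonol, by a borinate-templated methylation with MeI.
3. 4 ⇒ 1: two O–S bonds (O-3 and O-7) are put on quercetin. The catechol is masked in the flask as its phenylboronate, and the 5-OH is shielded by its hydrogen bond to C4=O.
4. Ring order: no ring is built. Rings A, C and B are bought intact in quercetin.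

Assumption: the target is a flat, achiral flavonol with no stereocentre, so there is no enantiomer to select, and the free-acid form drawn in the SMILES is taken as the deliverable.

**Step 1**
Reactants: 1 quercetin
Product: 4 bis(tetrabutylammonium) quercetin 3,7-di-O-sulfate, via quercetin 3',4'-O-phenylboronate 2 (not isolated), via boronate-masked 3,7-disulfate salt 3 (not isolated)
Conditions: PhB(OH)2 (1.05 equiv), pyridine/toluene, 60 °C, azeotropic removal of H2O; then Bu4NHSO4 (3 equiv), DCC (8 equiv), pyridine, 4 °C to rt, 72 h; then H2O/MeOH, filter, Et2O wash, LH-20 dextran gel (MeOH)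
Reagents that add atoms: tetrabutylammonium hydrogen sulfate CCCC[N+](CCCC)(CCCC)CCCC.OS(=O)(=O)[O-]; phenylboronic acid OB(O)c1ccccc1 (its atoms stay only in 2 and 3)
Why: Transient boronate protection followed by carbodiimide-mediated O-sulfation: the catechol is locked in a five-membered dioxaborole and the 5-OH is deactivated by chelation to the C4 carbonyl, so the DCC-activated hydrogen sulfate esterifies only the 7-OH and 3-OH, and water then releases the catechol; no stereocentre is formed.

**Step 2**
Reactants: 4 bis(tetrabutylammonium) quercetin 3,7-di-O-sulfate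
Product: 7 bis(tetrabutylammonium) isorhamnetin 3,7-di-O-sulfate, via catecholato(diphenyl)borate salt 5 (not isolated), via 4'-O-diphenylboryl 3'-O-methyl ether 6 (not isolated)
Conditions: Ph2BOH (1.1 equiv), Bu4NOH (1.0 M in MeOH, 1.0 equiv), MeCN, rt, Ar, strip with toluene; then MeI (3 equiv), 4 Å MS, MeCN, 45 °C, 24 h; then H2O/MeOH, Et2O wash, LH-20 dextran gel (MeOH)
Reagents that add atoms: iodomethane CI; diphenylborinic acid OB(c1ccccc1)c1ccccc1 (atoms only in 5 and 6); tetrabutylammonium hydroxide CCCC[N+](CCCC)(CCCC)CCCC.[OH-] (cation only in 5)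
Why: Proposed new method: borinate-templated meta-selective mono-O-methylation of a catechol, in which Ph2BOH and exactly one equivalent of Bu4NOH tie both catechol oxygens into the closed tetracoordinate borate 5, so that no free phenoxide is present and site selection follows intrinsic nucleophilicity rather than acidity; O-4' is drained by para conjugation into the C2=C3–C4=O system while O-3' is only meta to it, so the SN2 attack on MeI should come from O-3', the B–O3' bond breaks as the C–O bond forms, the neutral borinic ester 6 left on O-4' cannot be methylated again because no base remains, and the sulfate anions and the chelated 5-OH are not nucleophilic toward MeI; the closest known reaction types are diarylborinic acid-promoted regioselective monoalkylation of carbohydrate cis-1,2-diols and the dianion alkylation of 3,4-dihydroxybenzaldehyde at O-3; no stereocentre is formed.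

**Step 3**
Reactants: 7 bis(tetrabutylammonium) isorhamnetin 3,7-di-O-sulfate
Product: 8 isorhamnetin 3,7-di-O-sulfate
Conditions: sulfonated polystyrene cation-exchange resin (H+ form, 20 equiv), H2O/MeOH 9:1, 0–4 °C, fast elution; freeze-dry at once, store at −20 °C
Reagents that add atoms: none
Why: Cation exchange (salt metathesis): the lipophilic Bu4N+ is held strongly by the aromatic sulfonate resin, and acid-catalysed hydrolysis of aryl sulfate monoesters is slow in cold dilute solution; no stereocentre is formed.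

**Compound list**
1 | quercetin (3,5,7,3',4'-pentahydroxyflavone) | Oc1cc(-c2oc3cc(O)cc(O)c3c(=O)c2O)ccc1O | starting material
2 | quercetin 3',4'-O-phenylboronate (2-phenyl-1,3,2-benzodioxaborole fused on ring B) | O=c1c(O)c(-c2ccc3OB(c4ccccc4)Oc3c2)oc2cc(O)cc(O)c12 | intermediate (not isolated)
3 | bis(tetrabutylammonium) quercetin 3',4'-O-phenylboronate 3,7-di-O-sulfate | CCCC[N+](CCCC)(CCCC)CCCC.CCCC[N+](CCCC)(CCCC)CCCC.O=c1c(OS(=O)(=O)[O-])c(-c2ccc3OB(c4ccccc4)Oc3c2)oc2cc(OS(=O)(=O)[O-])cc(O)c12 | intermediate (not isolated)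
4 | bis(tetrabutylammonium) quercetin 3,7-di-O-sulfate | CCCC[N+](CCCC)(CCCC)CCCC.CCCC[N+](CCCC)(CCCC)CCCC.O=c1c(OS(=O)(=O)[O-])c(-c2ccc(O)c(O)c2)oc2cc(OS(=O)(=O)[O-])cc(O)c12 | intermediate
5 | tris(tetrabutylammonium) salt of the 3',4'-catecholato(diphenyl)borate of quercetin 3,7-di-O-sulfate | CCCC[N+](CCCC)(CCCC)CCCC.CCCC[N+](CCCC)(CCCC)CCCC.CCCC[N+](CCCC)(CCCC)CCCC.O=c1c(OS(=O)(=O)[O-])c(-c2ccc3O[B-](c4ccccc4)(c4ccccc4)Oc3c2)oc2cc(OS(=O)(=O)[O-])cc(O)c12 | intermediate (not isolated)
6 | bis(tetrabutylammonium) 4'-O-(diphenylboryl)isorhamnetin 3,7-di-O-sulfate | CCCC[N+](CCCC)(CCCC)CCCC.CCCC[N+](CCCC)(CCCC)CCCC.O=c1c(OS(=O)(=O)[O-])c(-c2ccc(OB(c3ccccc3)c3ccccc3)c(OC)c2)oc2cc(OS(=O)(=O)[O-])cc(O)c12 | intermediate (not isolated)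
7 | bis(tetrabutylammonium) isorhamnetin 3,7-di-O-sulfate | CCCC[N+](CCCC)(CCCC)CCCC.CCCC[N+](CCCC)(CCCC)CCCC.COc1cc(-c2oc3cc(OS(=O)(=O)[O-])cc(O)c3c(=O)c2OS(=O)(=O)[O-])ccc1O | intermediate
8 | isorhamnetin 3,7-di-O-sulfate (free acid, achiral) | COc1cc(-c2oc3cc(OS(=O)(=O)O)cc(O)c3c(=O)c2OS(=O)(=O)O)ccc1O | target

**Total step count:** 3. **Longest linear sequence:** 3.

**Steps most likely to fail**

**Step 2 (the proposed new step).**
- Failure modes: the closed borate 5 may be too weak a nucleophile for MeI. It may also open at the B–O4' bond and leak the 4'-phenoxide, which would give the 4'-O-methyl (tamarixetin-type) isomer. An NOE between OCH3 and H-2' tells the two isomers apart.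
- The fallback uses known chemistry, sets out from 4 and comes back at 7.
- One equivalent of Bu4NOH in DMF at 0 °C deprotonates the more acidic, para-conjugated 4'-OH. BnBr (1.0 equiv) then gives bis(tetrabutylammonium) 4'-O-benzylquercetin 3,7-di-O-sulfate F1.
- A second equivalent of Bu4NOH and MeI methylate the only remaining unchelated phenol. This gives bis(tetrabutylammonium) 4'-O-benzylisorhamnetin 3,7-di-O-sulfate F2.
- Hydrogenolysis (H2 1 atm, Pd/C, MeOH, rt) removes the benzyl ether, leaves the sulfates untouched and delivers 7.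

**Step 1.**
- Failure modes: the boronate may be lost or attacked at its B–O bonds in the pyridine/hydrogen sulfate medium, which exposes the 4'-OH to sulfation. The sluggish 3-OH may also stay incompletely esterified.
- The fallback replaces the transient mask with an isolable ketal, sets out from 1 and comes back at 4.
- Ph2CCl2 (1.5 equiv) in Ph2O at 175 °C for 30 min gives 3',4'-O-(diphenylmethylene)quercetin F3.
- Bu4NHSO4/DCC in pyridine converts it into bis(tetrabutylammonium) 3',4'-O-(diphenylmethylene)quercetin 3,7-di-O-sulfate F4.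
- Hydrogenolysis (H2, Pd/C, THF/MeOH, rt) frees the catechol and gives 4.

**Step 3.**
- Failure mode: the acid-labile 3-sulfate may hydrolyse on the strongly acidic resin surface, or when the free acid concentrates during freeze-drying.
- The fallback avoids the resin, sets out from 7 and comes back at 8.
- KOAc-saturated MeOH precipitates the stable, storable dipotassium isorhamnetin 3,7-di-O-sulfate F5.
- F5 is passed through a C18 reversed-phase column with cold 0.1% aqueous CF3CO2H/MeCN. K+ leaves in the void volume and the disulfate elutes with H+ as counter-ion.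
- The volatile acid is removed by lyophilisation to give 8.

**Further compounds**
F1 | step 2 | bis(tetrabutylammonium) 4'-O-benzylquercetin 3,7-di-O-sulfate | CCCC[N+](CCCC)(CCCC)CCCC.CCCC[N+](CCCC)(CCCC)CCCC.O=c1c(OS(=O)(=O)[O-])c(-c2ccc(OCc3ccccc3)c(O)c2)oc2cc(OS(=O)(=O)[O-])cc(O)c12
F2 | step 2 | bis(tetrabutylammonium) 4'-O-benzylisorhamnetin 3,7-di-O-sulfate | CCCC[N+](CCCC)(CCCC)CCCC.CCCC[N+](CCCC)(CCCC)CCCC.O=c1c(OS(=O)(=O)[O-])c(-c2ccc(OCc3ccccc3)c(OC)c2)oc2cc(OS(=O)(=O)[O-])cc(O)c12
F3 | step 1 | 3',4'-O-(diphenylmethylene)quercetin | O=c1c(O)c(-c2ccc3OC(c4ccccc4)(c4ccccc4)Oc3c2)oc2cc(O)cc(O)c12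
F4 | step 1 | bis(tetrabutylammonium) 3',4'-O-(diphenylmethylene)quercetin 3,7-di-O-sulfate | CCCC[N+](CCCC)(CCCC)CCCC.CCCC[N+](CCCC)(CCCC)CCCC.O=c1c(OS(=O)(=O)[O-])c(-c2ccc3OC(c4ccccc4)(c4ccccc4)Oc3c2)oc2cc(OS(=O)(=O)[O-])cc(O)c12
F5 | step 3 | dipotassium isorhamnetin 3,7-di-O-sulfate | [K+].[K+].COc1cc(-c2oc3cc(OS(=O)(=O)[O-])cc(O)c3c(=O)c2OS(=O)(=O)[O-])ccc1O
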